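**Retrosynthetic overview**

1. Target 26 ⇐ chroman-4-one 23: C4 is carried as a ketone and the C5 hydroxyl as OMe; the C4 carbonyl first directs BCl3 to the peri C5 methoxy group, then reduction and dehydration install C3=C4.
2. Key disconnection of the pyranone ring at C4–C4a and C3–C2: 23 ⇐ α-aryloxy diazoketone 21 by Wolff rearrangement (C2 migrates with retention onto the diazo carbon, which becomes C3) and Friedel–Crafts closure of the ketene carbon (C4) onto C4a.
3. Enabling feature: the benzene ring is penta-oxygenated and has one free position, C4a, ortho to O1 (on C8a) and to the C5 oxygen; C2 is a fully substituted carbon bound to O1, so it can be set beforehand as a tertiary α-aryloxy acid centre and moved intact.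
4. 21 ⇐ acid 19 ⇐ Mitsunobu inversion of tertiary α-hydroxy ester 13 with phenol 17; 13 ⇐ alkylation of the (R)-lactic acid dioxolanone 10 with iodide 7.
5. 7 ⇐ enantioselective endo Diels–Alder reaction of diene 3 with 2-methylene aldehyde 2 (the formyl group becomes the C1′ methyl). Ring order: cyclohexene (step 2), purchased benzene ring, pyran ring last (step 12).

Key step: step 12

Remark: chromene locants (O1, C2, C3, C4, C4a, C5–C8, C8a) are used for the bicycle and primed locants for the cyclohexene (C1′ quaternary, C2′ the CH(CH3) carbon). Commercial 3-methylpenta-1,3-diene is an E/Z mixture and is used in excess, because only the E isomer 3 reaches the s-cis geometry.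

**Route**

Step 1
Reactants: 1 4-[(tert-butyldimethylsilyl)oxy]butanal
Product: 2 4-[(tert-butyldimethylsilyl)oxy]-2-methylidenebutanal
Conditions: 37% aq. HCHO, pyrrolidine (10 mol%), EtCO2H (10 mol%), i-PrOH, 45 °C
Reagents that add atoms: formaldehyde, C=O
Why: Organocatalytic α-methylenation (Mannich condensation with formaldehyde through the enamine, then elimination of the amine) at the only α-CH2 group; the silyl ether is inert.

Step 2
Reactants: 2 4-[(tert-butyldimethylsilyl)oxy]-2-methylidenebutanal; 3 (3E)-3-methylpenta-1,3-diene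
Product: 4 (1R,2R)-1-{2-[(tert-butyldimethylsilyl)oxy]ethyl}-2,3-dimethylcyclohex-3-ene-1-carbaldehyde
Conditions: 3 (3 equiv), (S)-3,3-diphenyl-1-(2-methylphenyl)tetrahydro-1H,3H-pyrrolo[1,2-c][1,3,2]oxazaborole protonated by HNTf2 (20 mol%), CH2Cl2, −78 → −40 °C
Reagents that add atoms: none
Why: Lewis-acid-catalysed Diels–Alder reaction of a 2-substituted acrolein: the enal CH2 should bond to the unsubstituted diene terminus (the terminal methyl of the diene governs regiochemistry), the boron-bound formyl group should lie endo and so end cis to the C2 methyl, and the chiral oxazaborolidinium should block one enal face, which sets C1 and C2 together as (1R,2R); the (S)-catalyst is chosen by analogy with the facial sense expected for 2-methylacrolein, and the (R)-catalyst would give the mirror-image series.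

Step 3
Reactants: 4 (1R,2R)-1-{2-[(tert-butyldimethylsilyl)oxy]ethyl}-2,3-dimethylcyclohex-3-ene-1-carbaldehyde
Product: 6 2-[(1S,2S)-1,2,3-trimethylcyclohex-3-en-1-yl]ethan-1-ol, via hydrazone 5 (not isolated)
Conditions: N2H4·H2O (excess), KOH, diethylene glycol, 130 °C, then 200 °C
Reagents that add atoms: none
Why: Wolff–Kishner reduction (Huang–Minlon modification) should turn the neopentyl formyl group into the C1′ methyl group through hydrazone 5 without touching the non-epimerisable stereocentres or the isolated alkene, and the hot KOH/glycol medium should also cleave the primary silyl ether.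

Step 4
Reactants: 6 2-[(1S,2S)-1,2,3-trimethylcyclohex-3-en-1-yl]ethan-1-ol
Product: 7 (5S,6S)-5-(2-iodoethyl)-1,5,6-trimethylcyclohex-1-ene
Conditions: I2, PPh3, imidazole, CH2Cl2, 0 → 25 °C
Reagents that add atoms: iodine, II
Why: Appel-type iodination of the unhindered primary alcohol by SN2 displacement of the alkoxyphosphonium ion; no stereocentre is involved.

Step 5
Reactants: 8 (R)-lactic acid; 9 pivalaldehyde
Product: 10 (2R,5R)-2-tert-butyl-5-methyl-1,3-dioxolan-4-one
Conditions: p-TsOH·H2O (cat.), pentane, reflux (Dean–Stark trap); crystallisation at −78 °C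
Reagents that add atoms: none
Why: Acid-catalysed acetalisation of the α-hydroxy acid leaves C5 untouched and sets the acetal carbon; the cis-(2R,5R) isomer should be the major acetal and is freed of its trans isomer by crystallisation.

Step 6
Reactants: 10 (2R,5R)-2-tert-butyl-5-methyl-1,3-dioxolan-4-one; 7 (5S,6S)-5-(2-iodoethyl)-1,5,6-trimethylcyclohex-1-ene
Product: 12 (2R,5S)-2-tert-butyl-5-methyl-5-{2-[(1S,2S)-1,2,3-trimethylcyclohex-3-en-1-yl]ethyl}-1,3-dioxolan-4-one, via lithium enolate 11 (not isolated)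
Conditions: 10 (1.5 equiv), LiN(i-Pr)2, THF, −78 °C; then 7, DMPU, −78 → −30 °C
Reagents that add atoms: none
Why: Enolate alkylation with self-regeneration of the stereocentre: the planar lithium enolate 11 should be alkylated on the face anti to the tert-butyl group of the acetal carbon, so the new C–C bond takes the place of the former C5–H with retention and C5 becomes (S).

Step 7
Reactants: 12 (2R,5S)-2-tert-butyl-5-methyl-5-{2-[(1S,2S)-1,2,3-trimethylcyclohex-3-en-1-yl]ethyl}-1,3-dioxolan-4-one
Product: 13 methyl (2S)-2-hydroxy-2-methyl-4-[(1S,2S)-1,2,3-trimethylcyclohex-3-en-1-yl]butanoate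
Conditions: NaOMe (0.2 equiv), MeOH, 0 → 25 °C
Reagents that add atoms: methanol, CO
Why: Base-catalysed methanolysis of the acyl acetal (transesterification, then loss of pivalaldehyde from the hemiacetal) should free the tertiary α-hydroxy ester without breaking any bond at the stereocentre.

Step 8
Reactants: 14 1,2,3,4-tetramethoxybenzene
Product: 17 2,3,4,5-tetramethoxyphenol, via aryllithium 15 (not isolated), via boronic ester 16 (not isolated)
Conditions: n-BuLi, TMEDA, THF, 0 °C; B(OMe)3, −78 → 25 °C; then 30% H2O2, AcOH, 0 → 25 °C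
Reagents that add atoms: hydrogen peroxide, OO
Why: Directed ortho-lithiation next to a methoxy group, borylation and oxidative C–B to C–O conversion; the two ring C–H positions of the twofold-symmetric arene are equivalent, so only one phenol can form.

Step 9
Reactants: 13 methyl (2S)-2-hydroxy-2-methyl-4-[(1S,2S)-1,2,3-trimethylcyclohex-3-en-1-yl]butanoate; 17 2,3,4,5-tetramethoxyphenol
Product: 18 methyl (2R)-2-methyl-2-(2,3,4,5-tetramethoxyphenoxy)-4-[(1S,2S)-1,2,3-trimethylcyclohex-3-en-1-yl]butanoate
Conditions: PPh3, DIAD, toluene, 0 → 40 °C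
Reagents that add atoms: none
Why: Mitsunobu etherification of a tertiary α-hydroxy ester: the adjacent ester group disfavours ionisation and allows SN2 attack of the phenoxide on the alkoxyphosphonium ion, so the C–O bond should form with inversion and C2 becomes (R).

Step 10
Reactants: 18 methyl (2R)-2-methyl-2-(2,3,4,5-tetramethoxyphenoxy)-4-[(1S,2S)-1,2,3-trimethylcyclohex-3-en-1-yl]butanoate
Product: 19 (2R)-2-methyl-2-(2,3,4,5-tetramethoxyphenoxy)-4-[(1S,2S)-1,2,3-trimethylcyclohex-3-en-1-yl]butanoic acid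
Conditions: LiOH·H2O, THF/MeOH/H2O, 50 °C; then 1 M HCl, 0 °C
Reagents that add atoms: lithium hydroxide, [Li+].[OH-]
Why: Saponification of the methyl ester; the α-carbon is quaternary, so neither epimerisation nor E1cB loss of the aryloxy group is possible.

Step 11
Reactants: 19 (2R)-2-methyl-2-(2,3,4,5-tetramethoxyphenoxy)-4-[(1S,2S)-1,2,3-trimethylcyclohex-3-en-1-yl]butanoic acid
Product: 21 (3R)-1-diazo-3-methyl-3-(2,3,4,5-tetramethoxyphenoxy)-5-[(1S,2S)-1,2,3-trimethylcyclohex-3-en-1-yl]pentan-2-one, via acid chloride 20 (not isolated)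
Conditions: 1-chloro-N,N,2-trimethylprop-1-en-1-amine, CH2Cl2, 0 → 25 °C; then CH2N2, Et3N, Et2O, 0 °C
Reagents that add atoms: diazomethane, C=[N+]=[N-]
Why: Acylation of diazomethane by the acid chloride (first stage of an Arndt–Eistert sequence, Et3N as HCl scavenger); the neutral chloroenamine avoids HCl near the cyclohexene, and the quaternary α-carbon rules out ketene formation and epimerisation.

Step 12
Reactants: 21 (3R)-1-diazo-3-methyl-3-(2,3,4,5-tetramethoxyphenoxy)-5-[(1S,2S)-1,2,3-trimethylcyclohex-3-en-1-yl]pentan-2-one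
Product: 23 (2R)-5,6,7,8-tetramethoxy-2-methyl-2-{2-[(1S,2S)-1,2,3-trimethylcyclohex-3-en-1-yl]ethyl}-2,3-dihydro-4H-chromen-4-one, via ketene 22 (not isolated)
Conditions: hν (blue LEDs, 450 nm), CH2Cl2 (0.01 M), −40 °C, until N2 evolution ends; then BF3·OEt2 (20 mol%), −78 → −20 °C, same flask
Reagents that add atoms: none
Why: Proposed new method: irradiation should expel N2 from the s-Z diazoketone with concerted 1,2-shift of the tertiary α-aryloxyalkyl carbon C2 from the carbonyl carbon (future C4) to the diazo carbon (future C3), which forms C3–C2 with retention at C2 exactly as in the Wolff step of an Arndt–Eistert homologation of an α-stereogenic acid, and gives ketene 22, which has no nucleophile to react with until BF3 is added. BF3 coordination makes the ketene carbon C4 acylium-like, and the only unsubstituted arene carbon, C4a (ortho to the O1-bearing C8a, ortho to the C5 methoxy and para to the C7 methoxy), should attack it in a 6-exo-dig Friedel–Crafts closure that forms C4–C4a and the pyranone ring; proton loss and ketonisation of the boron enolate then release the catalyst. The closest known reaction types are the photochemical Wolff rearrangement of α-alkoxy diazoketones, the Lewis-acid-promoted Friedel–Crafts acylation of arenes by ketenes and the acid-mediated closure of 3-aryloxypropanoic acids to chroman-4-ones; what is new is the capture of a Wolff ketene by C-acylation of a tethered arene in the same flask. No stereocentre is created: C2 is carried over by the retentive shift and the cyclohexene centres are remote. The step needs migration to outrun carbene-type C–H insertion or arene addition, which the bulky tertiary α-carbon should secure by enforcing the s-Z conformer, and it needs acylation to outrun ketene dimerisation and ionisation of the C2–O1 bond, which high dilution, low temperature, a catalytic Lewis acid and the very electron-rich, singly unsubstituted arene are expected to secure.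

Step 13
Reactants: 23 (2R)-5,6,7,8-tetramethoxy-2-methyl-2-{2-[(1S,2S)-1,2,3-trimethylcyclohex-3-en-1-yl]ethyl}-2,3-dihydro-4H-chromen-4-one
Product: 24 (2R)-5-hydroxy-6,7,8-trimethoxy-2-methyl-2-{2-[(1S,2S)-1,2,3-trimethylcyclohex-3-en-1-yl]ethyl}-2,3-dihydro-4H-chromen-4-one
Conditions: BCl3 (1.2 equiv), CH2Cl2, −78 → −20 °C; then H2O, 0 °C
Reagents that add atoms: none
Why: Chelation-directed ether cleavage: boron binds the C4 carbonyl oxygen and the peri C5 methoxy oxygen in a six-membered chelate, so chloride should remove only that methyl group and leave the C6, C7 and C8 methoxy groups and the O1–C2 bond intact.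

Step 14
Reactants: 24 (2R)-5-hydroxy-6,7,8-trimethoxy-2-methyl-2-{2-[(1S,2S)-1,2,3-trimethylcyclohex-3-en-1-yl]ethyl}-2,3-dihydro-4H-chromen-4-one
Product: 25 (2R,4RS)-6,7,8-trimethoxy-2-methyl-2-{2-[(1S,2S)-1,2,3-trimethylcyclohex-3-en-1-yl]ethyl}-3,4-dihydro-2H-chromene-4,5-diol
Conditions: NaBH4, THF/MeOH, 0 °C
Reagents that add atoms: none
Why: Hydride reduction of the aryl ketone; the new C4 carbinol centre should form as an epimer mixture, which is of no consequence because C4 becomes sp2 in the next step.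

Step 15
Reactants: 25 (2R,4RS)-6,7,8-trimethoxy-2-methyl-2-{2-[(1S,2S)-1,2,3-trimethylcyclohex-3-en-1-yl]ethyl}-3,4-dihydro-2H-chromene-4,5-diol
Product: 26 (2R)-6,7,8-trimethoxy-2-methyl-2-{2-[(1S,2S)-1,2,3-trimethylcyclohex-3-en-1-yl]ethyl}-2H-chromen-5-ol
Conditions: PPTS (10 mol%), toluene, 60 °C, dark
Reagents that add atoms: none
Why: Acid-catalysed dehydration of the benzylic alcohol through the cation stabilised by the ortho C5 hydroxyl (ortho-quinone methide character); only C3 carries a β-hydrogen, so C3=C4 should form regiospecifically, while mild acid, moderate temperature and exclusion of light protect the cyclohexene and prevent electrocyclic ring opening of the 2H-chromene that would scramble C2.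

**Compound list**

1 | 4-[(tert-butyldimethylsilyl)oxy]butanal | O=CCCCO[Si](C)(C)C(C)(C)C | starting material
2 | 4-[(tert-butyldimethylsilyl)oxy]-2-methylidenebutanal | C=C(C=O)CCO[Si](C)(C)C(C)(C)C | intermediate
3 | (3E)-3-methylpenta-1,3-diene | C=C/C(C)=C/C | starting material
4 | (1R,2R)-1-{2-[(tert-butyldimethylsilyl)oxy]ethyl}-2,3-dimethylcyclohex-3-ene-1-carbaldehyde | CC(C)(C)[Si](C)(C)OCC[C@]1(C=O)CCC=C(C)[C@H]1C | intermediate
5 | hydrazone of 4, (1R,2R)-1-{2-[(tert-butyldimethylsilyl)oxy]ethyl}-2,3-dimethylcyclohex-3-ene-1-carbaldehyde hydrazone | CC(C)(C)[Si](C)(C)OCC[C@]1(C=NN)CCC=C(C)[C@H]1C | intermediate (not isolated)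
6 | 2-[(1S,2S)-1,2,3-trimethylcyclohex-3-en-1-yl]ethan-1-ol | OCC[C@]1(C)CCC=C(C)[C@H]1C | intermediate
7 | (5S,6S)-5-(2-iodoethyl)-1,5,6-trimethylcyclohex-1-ene | ICC[C@]1(C)CCC=C(C)[C@H]1C | intermediate
8 | (R)-lactic acid | C[C@@H](O)C(=O)O | starting material
9 | pivalaldehyde | CC(C)(C)C=O | starting material
10 | (2R,5R)-2-tert-butyl-5-methyl-1,3-dioxolan-4-one | C[C@H]1O[C@@H](C(C)(C)C)OC1=O | intermediate
11 | lithium (2R)-2-tert-butyl-5-methyl-1,3-dioxol-4-olate | CC1=C([O-])O[C@H](C(C)(C)C)O1.[Li+] | intermediate (not isolated)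
12 | (2R,5S)-2-tert-butyl-5-methyl-5-{2-[(1S,2S)-1,2,3-trimethylcyclohex-3-en-1-yl]ethyl}-1,3-dioxolan-4-one | C[C@@]1(CC[C@]2(C)CCC=C(C)[C@H]2C)O[C@@H](C(C)(C)C)OC1=O | intermediate
13 | methyl (2S)-2-hydroxy-2-methyl-4-[(1S,2S)-1,2,3-trimethylcyclohex-3-en-1-yl]butanoate | O[C@@](C)(CC[C@]1(C)CCC=C(C)[C@H]1C)C(=O)OC | intermediate
14 | 1,2,3,4-tetramethoxybenzene | COc1ccc(OC)c(OC)c1OC | starting material
15 | (2,3,4,5-tetramethoxyphenyl)lithium | [Li]c1cc(OC)c(OC)c(OC)c1OC | intermediate (not isolated)
16 | dimethyl (2,3,4,5-tetramethoxyphenyl)boronate | COB(OC)c1cc(OC)c(OC)c(OC)c1OC | intermediate (not isolated)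
17 | 2,3,4,5-tetramethoxyphenol | COc1cc(O)c(OC)c(OC)c1OC | intermediate
18 | methyl (2R)-2-methyl-2-(2,3,4,5-tetramethoxyphenoxy)-4-[(1S,2S)-1,2,3-trimethylcyclohex-3-en-1-yl]butanoate | COc1cc(O[C@](C)(CC[C@]2(C)CCC=C(C)[C@H]2C)C(=O)OC)c(OC)c(OC)c1OC | intermediate
19 | (2R)-2-methyl-2-(2,3,4,5-tetramethoxyphenoxy)-4-[(1S,2S)-1,2,3-trimethylcyclohex-3-en-1-yl]butanoic acid | COc1cc(O[C@](C)(CC[C@]2(C)CCC=C(C)[C@H]2C)C(=O)O)c(OC)c(OC)c1OC | intermediate
20 | (2R)-2-methyl-2-(2,3,4,5-tetramethoxyphenoxy)-4-[(1S,2S)-1,2,3-trimethylcyclohex-3-en-1-yl]butanoyl chloride | COc1cc(O[C@](C)(CC[C@]2(C)CCC=C(C)[C@H]2C)C(=O)Cl)c(OC)c(OC)c1OC | intermediate (not isolated)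
21 | (3R)-1-diazo-3-methyl-3-(2,3,4,5-tetramethoxyphenoxy)-5-[(1S,2S)-1,2,3-trimethylcyclohex-3-en-1-yl]pentan-2-one | COc1cc(O[C@](C)(CC[C@]2(C)CCC=C(C)[C@H]2C)C(=O)C=[N+]=[N-])c(OC)c(OC)c1OC | intermediate
22 | (3R)-3-methyl-3-(2,3,4,5-tetramethoxyphenoxy)-5-[(1S,2S)-1,2,3-trimethylcyclohex-3-en-1-yl]pent-1-en-1-one (ketene) | COc1cc(O[C@](C)(CC[C@]2(C)CCC=C(C)[C@H]2C)C=C=O)c(OC)c(OC)c1OC | intermediate (not isolated)
23 | (2R)-5,6,7,8-tetramethoxy-2-methyl-2-{2-[(1S,2S)-1,2,3-trimethylcyclohex-3-en-1-yl]ethyl}-2,3-dihydro-4H-chromen-4-one | COc1c(OC)c2c(c(OC)c1OC)O[C@](C)(CC[C@]1(C)CCC=C(C)[C@H]1C)CC2=O | intermediate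
24 | (2R)-5-hydroxy-6,7,8-trimethoxy-2-methyl-2-{2-[(1S,2S)-1,2,3-trimethylcyclohex-3-en-1-yl]ethyl}-2,3-dihydro-4H-chromen-4-one | COc1c(O)c2c(c(OC)c1OC)O[C@](C)(CC[C@]1(C)CCC=C(C)[C@H]1C)CC2=O | intermediate
25 | (2R,4RS)-6,7,8-trimethoxy-2-methyl-2-{2-[(1S,2S)-1,2,3-trimethylcyclohex-3-en-1-yl]ethyl}-3,4-dihydro-2H-chromene-4,5-diol (C4 epimers) | COc1c(O)c2c(c(OC)c1OC)O[C@](C)(CC[C@]1(C)CCC=C(C)[C@H]1C)CC2O | intermediate
26 | (2R)-6,7,8-trimethoxy-2-methyl-2-{2-[(1S,2S)-1,2,3-trimethylcyclohex-3-en-1-yl]ethyl}-2H-chromen-5-ol | COc1c(O)c2c(c(OC)c1OC)O[C@](C)(CC[C@]1(C)CCC=C(C)[C@H]1C)C=C2 | target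

**Step count and risks**

Total step count: 15. Longest linear sequence: 13 steps (steps 1–4, 6, 7, 9–15).

Steps most likely to fail:

1. Step 12 (Proposed new method). The ketene may be lost to dimerisation or to traces of water before it acylates C4a. The excited diazoketone may react through carbene-type C–H or arene insertion instead of the 1,2-shift. The Lewis acid may ionise the C2–O1 bond and erode the configuration at C2. The fallback uses known chemistry, sets out from diazoketone 21 and comes back at chromanone 23. The Wolff rearrangement is run under ordinary Arndt–Eistert conditions (hν, THF/H2O), so that water captures the ketene and gives (3R)-3-methyl-3-(2,3,4,5-tetramethoxyphenoxy)-5-[(1S,2S)-1,2,3-trimethylcyclohex-3-en-1-yl]pentanoic acid F1. Trifluoroacetic anhydride (CH2Cl2, 0 °C) converts F1 into its mixed trifluoroacetic anhydride F2, which should acylate C4a in the same flask (the established Friedel–Crafts closure of 3-aryloxypropanoic acids to chroman-4-ones) and give 23.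

2. Step 9. The activated tertiary alcohol may eliminate to the α,β-unsaturated ester, may ionise with loss of stereochemical fidelity, or may fail to react because of hindrance. The fallback forms the aryl–oxygen bond on the other side of the oxygen, with retention at C2, and therefore uses the C2-epimeric alcohol; it sets out from iodide 7 and comes back at ester 18. (S)-Lactic acid and pivalaldehyde 9 give (2S,5S)-2-tert-butyl-5-methyl-1,3-dioxolan-4-one F3. Alkylation of F3 with 7 as in step 6 gives (2S,5R)-2-tert-butyl-5-methyl-5-{2-[(1S,2S)-1,2,3-trimethylcyclohex-3-en-1-yl]ethyl}-1,3-dioxolan-4-one F4, and methanolysis as in step 7 gives methyl (2R)-2-hydroxy-2-methyl-4-[(1S,2S)-1,2,3-trimethylcyclohex-3-en-1-yl]butanoate F5. Aryllithium 15 is quenched with I2 to 1-iodo-2,3,4,5-tetramethoxybenzene F6, which is oxidised (mCPBA, TsOH·H2O) and coupled with 1,3,5-trimethoxybenzene to (2,3,4,5-tetramethoxyphenyl)(2,4,6-trimethoxyphenyl)iodonium tosylate F7. The sodium alkoxide of F5 (NaN(SiMe3)2, toluene) should be O-arylated by F7 (metal-free arylation of tertiary alkoxides by diaryliodonium salts, the trimethoxyphenyl group staying on iodine) without touching C2, which gives 18.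

3. Step 2. Facial or endo/exo selectivity may be poor, and the two methyl groups of the diene exert opposing directing effects, so the regioisomeric adduct may compete. The fallback sets the C2′ centre with a chiral auxiliary and the quaternary centre by enolate alkylation; it sets out from diene 3 and comes back at aldehyde 4. (R)-4-Benzyloxazolidin-2-one is N-acylated with acryloyl chloride to (4R)-3-acryloyl-4-benzyloxazolidin-2-one F8. The Et2AlCl-promoted Diels–Alder reaction of F8 with 3 (CH2Cl2, −78 °C; endo addition anti to the benzyl group of the chelated s-cis imide) should give (4R)-4-benzyl-3-[(1S,2S)-2,3-dimethylcyclohex-3-ene-1-carbonyl]oxazolidin-2-one F9. MeOMgBr in MeOH gives methyl (1S,2S)-2,3-dimethylcyclohex-3-ene-1-carboxylate F10. Deprotonation with LiN(i-Pr)2 and alkylation with tert-butyl(2-iodoethoxy)dimethylsilane, anti to the neighbouring C2 methyl group, should give methyl (1R,2R)-1-{2-[(tert-butyldimethylsilyl)oxy]ethyl}-2,3-dimethylcyclohex-3-ene-1-carboxylate F11. LiAlH4 gives [(1R,2R)-1-{2-[(tert-butyldimethylsilyl)oxy]ethyl}-2,3-dimethylcyclohex-3-en-1-yl]methanol F12, and Swern oxidation gives 4.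

**Further compounds**

F1 | step 12 | (3R)-3-methyl-3-(2,3,4,5-tetramethoxyphenoxy)-5-[(1S,2S)-1,2,3-trimethylcyclohex-3-en-1-yl]pentanoic acid | COc1cc(O[C@](C)(CC[C@]2(C)CCC=C(C)[C@H]2C)CC(=O)O)c(OC)c(OC)c1OC
F2 | step 12 | (3R)-3-methyl-3-(2,3,4,5-tetramethoxyphenoxy)-5-[(1S,2S)-1,2,3-trimethylcyclohex-3-en-1-yl]pentanoic trifluoroacetic anhydride | COc1cc(O[C@](C)(CC[C@]2(C)CCC=C(C)[C@H]2C)CC(=O)OC(=O)C(F)(F)F)c(OC)c(OC)c1OC
F3 | step 9 | (2S,5S)-2-tert-butyl-5-methyl-1,3-dioxolan-4-one | C[C@@H]1O[C@H](C(C)(C)C)OC1=O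
F4 | step 9 | (2S,5R)-2-tert-butyl-5-methyl-5-{2-[(1S,2S)-1,2,3-trimethylcyclohex-3-en-1-yl]ethyl}-1,3-dioxolan-4-one | C[C@]1(CC[C@]2(C)CCC=C(C)[C@H]2C)O[C@H](C(C)(C)C)OC1=O
F5 | step 9 | methyl (2R)-2-hydroxy-2-methyl-4-[(1S,2S)-1,2,3-trimethylcyclohex-3-en-1-yl]butanoate | O[C@](C)(CC[C@]1(C)CCC=C(C)[C@H]1C)C(=O)OC
F6 | step 9 | 1-iodo-2,3,4,5-tetramethoxybenzene | COc1cc(I)c(OC)c(OC)c1OC
F7 | step 9 | (2,3,4,5-tetramethoxyphenyl)(2,4,6-trimethoxyphenyl)iodonium 4-methylbenzenesulfonate | COc1cc([I+]c2c(OC)cc(OC)cc2OC)c(OC)c(OC)c1OC.Cc1ccc(cc1)S(=O)(=O)[O-]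
F8 | step 2 | (4R)-3-acryloyl-4-benzyloxazolidin-2-one | C=CC(=O)N1[C@H](Cc2ccccc2)COC1=O
F9 | step 2 | (4R)-4-benzyl-3-[(1S,2S)-2,3-dimethylcyclohex-3-ene-1-carbonyl]oxazolidin-2-one | O=C([C@H]1CCC=C(C)[C@H]1C)N1[C@H](Cc2ccccc2)COC1=O
F10 | step 2 | methyl (1S,2S)-2,3-dimethylcyclohex-3-ene-1-carboxylate | COC(=O)[C@H]1CCC=C(C)[C@H]1C
F11 | step 2 | methyl (1R,2R)-1-{2-[(tert-butyldimethylsilyl)oxy]ethyl}-2,3-dimethylcyclohex-3-ene-1-carboxylate | CC(C)(C)[Si](C)(C)OCC[C@]1(C(=O)OC)CCC=C(C)[C@H]1C
F12 | step 2 | [(1R,2R)-1-{2-[(tert-butyldimethylsilyl)oxy]ethyl}-2,3-dimethylcyclohex-3-en-1-yl]methanol | CC(C)(C)[Si](C)(C)OCC[C@]1(CO)CCC=C(C)[C@H]1C
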